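The constants make this a race: the second coupling's constant, 0.15 L mol⁻¹ h⁻¹, is larger than the first's, 0.052 L mol⁻¹ h⁻¹, and the side step's, 0.019 L mol⁻¹ h⁻¹, is smaller than both, but that step feeds on starting material instead of coupling partner.

| setting | summer | winter | dusk |
|---|---|---|---|
| starting material | 0.75 M | 0.75 M | 0.75 M |
| coupling partner | 0.400 equiv | 1.20 equiv | 4.00 equiv |
| time | 20 d | 20 d | 20 d |

    starting material + coupling partner → single product + by-product (k1 = 0.052 L mol⁻¹ h⁻¹)
    coupling partner + single product → double product + by-product (k2 = 0.15 L mol⁻¹ h⁻¹)
    coupling partner + double product → triple product + by-product (k3 = 0.27 L mol⁻¹ h⁻¹)
    coupling partner + triple product → tetra adduct + by-product (k4 = 0.025 L mol⁻¹ h⁻¹)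
    starting material + single product → side product (k5 = 0.019 L mol⁻¹ h⁻¹)

1. [single product] at the end for summer, winter, dusk, in this order
2. the course of these numbers from the first flask to the last (rises, then falls / hardly changes / falls, then rises / rises all the way / falls all the way)

- in percentages every species weighs as the starting material in it: one side product counts as two
- "hardly changes" means that all values lie within two and a half points (for a concentration: within two and a half percent of the largest)
- run time (summer): 20 d

My reckoning builds the flask one process at a time.

1. I take the first coupling by itself: in summer the ceiling for c(single product) is the coupling partner charged, 0.300 M, the limiting reagent, and in winter and dusk it is the starting material charged, 0.75 M.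

2. I add the second coupling, whose constant is larger than the first's, so that single product first builds up and then, once enough of it stands, is used as fast as it forms. With coupling partner in excess both couplings are pseudo-first-order on one clock, so c(single product) follows c(starting material) at a ratio of 0.531, and the dusk number falls with the starting material.

3. I add the side step and compare rates at one moment. At summer's charge the side step takes single product at 0.317 of the rate of the second coupling. This is my drain ratio, c(starting material) times the side step's constant over c(coupling partner) times the second coupling's constant, with c(single product) cancelling.

4. I ask how it drifts: coupling partner falls faster than starting material in summer, so the ratio climbs, and the side step's half-life on single product, 2.0 d at charged concentrations, is shorter than the time. Summer should therefore end low. Winter starts at 0.106 and has less starting material left to drain with, so it should end higher. Dusk starts at 0.0317, and there c(single product) should go down with c(starting material) as in step 2.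

5. I put rough numbers on this. I let each starting material that reacts take two coupling partners, which leaves 0.600 M of it in summer and 0.300 M in winter; I start c(single product) at 0.531 of that and let the side step wear it down at that c(starting material) for the whole time, which gives 0.00134 M for summer and 0.0103 M for winter. In dusk, after three couplings, coupling partner and triple product each stand near 0.75 M and fall together by the fourth coupling, and the first coupling runs on the time integral of c(coupling partner) this allows, which gives 0.00331 M, on the high side since this integral leaves out the early hours. I commit to a row that rises, then falls.

The forecast gives 0.0027 M, 0.012 M and 0.0013 M, so rises, then falls, with the ground for dusk that “excess partner persists”.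

The simulation gives 0.00292 M, 0.0170 M and 1.26 × 10⁻⁴ M, so rises, then falls. The forecast's dusk value is ten times the simulated one.

In summer the drain ratio reads 0.46 at 0.506 d, up from 0.317 at the charge, and coupling partner stands at 0% of its charge by 10.0 d. The run without the side step proves its weight: summer then ends at 0.129 M instead of 0.00292 M, a factor of 44.2. Dusk starts at a ratio ten times lower, at 0.0317, and keeps 4.28% of its coupling partner to the end, where side product holds 3.37% against summer's 36.7%.

The constants were set for the occasion; the rest is arithmetic.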